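**Assumption:** the target (7,4'-dihydroxy-3,5,6,8-tetramethoxyflavone) has no stereocentre and no stereogenic double bond, so "single enantiomer" requires no stereocontrol. Compounds 1, 6 and 7 are taken as commercially available.

## Retrosynthetic overview

1. Target 16 ⇐ double O-debenzylation of the 7,4'-dibenzyl ether 15.
2. 3-OMe of 15 ⇐ Cu-catalysed C–O coupling of MeOH with 3-iodoflavone 14, not the usual chalcone/Algar–Flynn–Oyamada or Allan–Robinson route.
3. Pyranone ring (the only ring formed) ⇐ demethylative 6-endo iodocyclisation (ICl) of ynone 12. The aryl ketone of 12 is mirror-symmetric (2,3,5,6-tetramethoxy-4-benzyloxy), so either ortho-OMe closes to the same chromone and the 5,6,8-OMe/7-OBn pattern is fixed by symmetry.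
4. Ynone 12 ⇐ aryllithium 10 (directed lithiation of 5) + alkynyl Weinreb amide 9.
5. 5 ⇐ 1,2,4,5-tetramethoxybenzene 1 (lithiation/borylation/oxidation, then benzylation); 9 ⇐ alkyne 6 + carbamoyl chloride 7.

## Route

**Step 1**
Reactants: 1 1,2,4,5-tetramethoxybenzene
Product: 4 2,3,5,6-tetramethoxyphenol, via aryllithium 2 (not isolated), via dimethyl arylboronate 3 (not isolated)
Conditions: n-BuLi (1.1 equiv), TMEDA, THF, 0 °C → rt; B(OMe)3, −78 °C → rt; then AcOH, 30% aq. H2O2, 0 °C → rt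
Reagents that add atoms: hydrogen peroxide, OO
Why: Directed ortho-metalation at one of the two equivalent C–H positions flanked by two OMe groups, then borylation and oxidative C–B to C–O conversion, gives the phenol with no regiochemical ambiguity.

**Step 2**
Reactants: 4 2,3,5,6-tetramethoxyphenol
Product: 5 3-(benzyloxy)-1,2,4,5-tetramethoxybenzene
Conditions: BnBr, K2CO3, DMF, 50 °C
Reagents that add atoms: benzyl bromide, BrCc1ccccc1
Why: Williamson ether synthesis marks the future 7-oxygen with a group that survives organolithium, ICl and Cu/carbonate conditions and is removed by hydrogenolysis.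

**Step 3**
Reactants: 6 1-(benzyloxy)-4-ethynylbenzene; 7 N-methoxy-N-methylcarbamoyl chloride
Product: 9 3-[4-(benzyloxy)phenyl]-N-methoxy-N-methylprop-2-ynamide, via lithium acetylide 8 (not isolated)
Conditions: n-BuLi, THF, −78 °C; then 7, −78 → 0 °C
Reagents that add atoms: none
Why: Acylation of a lithium acetylide with a carbamoyl chloride is a standard preparation of alkynyl Weinreb amides.

**Step 4**
Reactants: 5 3-(benzyloxy)-1,2,4,5-tetramethoxybenzene; 9 3-[4-(benzyloxy)phenyl]-N-methoxy-N-methylprop-2-ynamide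
Product: 12 3-[4-(benzyloxy)phenyl]-1-[4-(benzyloxy)-2,3,5,6-tetramethoxyphenyl]prop-2-yn-1-one, via aryllithium 10 (not isolated), via tetrahedral lithium adduct 11 (not isolated)
Conditions: 5, n-BuLi, TMEDA, THF, 0 °C, 1 h; add to 9, THF, −78 °C; quench at −78 °C into cold 1 M HCl
Reagents that add atoms: none
Why: Directed ortho-metalation at the last ring C–H (between two OMe groups) followed by Weinreb ketone synthesis; the chelated adduct 11 prevents over-addition, and the cold acidic quench protonates the released MeNHOMe before it can add to the ynone.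

**Step 5**
Reactants: 12 3-[4-(benzyloxy)phenyl]-1-[4-(benzyloxy)-2,3,5,6-tetramethoxyphenyl]prop-2-yn-1-one
Product: 14 7-(benzyloxy)-2-[4-(benzyloxy)phenyl]-3-iodo-5,6,8-trimethoxy-4H-chromen-4-one, via O-methyl oxonium chloride 13 (not isolated)
Conditions: ICl (1.2 equiv), CH2Cl2, −78 °C, 30 min; aq. Na2S2O3
Reagents that add atoms: iodine monochloride, ClI
Why: Larock-type electrophilic iodocyclisation: the ICl-activated alkyne is attacked 6-endo by an ortho-OMe oxygen (favoured by the electron-rich 4-benzyloxyphenyl terminus) and chloride demethylates the oxonium; the two ortho-OMe groups are equivalent, so only one chromone can form.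

**Step 6**
Reactants: 14 7-(benzyloxy)-2-[4-(benzyloxy)phenyl]-3-iodo-5,6,8-trimethoxy-4H-chromen-4-one
Product: 15 7-(benzyloxy)-2-[4-(benzyloxy)phenyl]-3,5,6,8-tetramethoxy-4H-chromen-4-one
Conditions: CuI (10 mol %), 3,4,7,8-tetramethyl-1,10-phenanthroline (20 mol %), Cs2CO3 (2 equiv), MeOH/toluene 1:1, 90 °C, sealed tube
Reagents that add atoms: methanol, CO
Why: Ullmann-type Cu(I)/phenanthroline C–O coupling of an sp2 iodide with an aliphatic alcohol installs the 3-OMe directly, with carbonate as a base mild enough to spare the pyranone ring.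

**Step 7**
Reactants: 15 7-(benzyloxy)-2-[4-(benzyloxy)phenyl]-3,5,6,8-tetramethoxy-4H-chromen-4-one
Product: 16 7-hydroxy-2-(4-hydroxyphenyl)-3,5,6,8-tetramethoxy-4H-chromen-4-one (target)
Conditions: H2 (1 atm), 10% Pd/C, EtOAc/MeOH, rt
Reagents that add atoms: none
Why: Catalytic hydrogenolysis cleaves both benzyl ethers at once, while the tetrasubstituted C2=C3 bond of the flavone and the methyl ethers are inert at 1 atm.

## Compound list

1 | 1,2,4,5-tetramethoxybenzene | COc1cc(OC)c(OC)cc1OC | starting material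
2 | (2,3,5,6-tetramethoxyphenyl)lithium | [Li]c1c(OC)c(OC)cc(OC)c1OC | intermediate
3 | dimethyl (2,3,5,6-tetramethoxyphenyl)boronate | COB(OC)c1c(OC)c(OC)cc(OC)c1OC | intermediate
4 | 2,3,5,6-tetramethoxyphenol | COc1cc(OC)c(OC)c(O)c1OC | intermediate
5 | 3-(benzyloxy)-1,2,4,5-tetramethoxybenzene | COc1cc(OC)c(OC)c(OCc2ccccc2)c1OC | intermediate
6 | 1-(benzyloxy)-4-ethynylbenzene | C#Cc1ccc(OCc2ccccc2)cc1 | starting material
7 | N-methoxy-N-methylcarbamoyl chloride | CON(C)C(=O)Cl | starting material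
8 | lithium [4-(benzyloxy)phenyl]acetylide | [Li]C#Cc1ccc(OCc2ccccc2)cc1 | intermediate
9 | 3-[4-(benzyloxy)phenyl]-N-methoxy-N-methylprop-2-ynamide | CON(C)C(=O)C#Cc1ccc(OCc2ccccc2)cc1 | intermediate
10 | [4-(benzyloxy)-2,3,5,6-tetramethoxyphenyl]lithium | [Li]c1c(OC)c(OC)c(OCc2ccccc2)c(OC)c1OC | intermediate
11 | lithium 3-[4-(benzyloxy)phenyl]-1-[4-(benzyloxy)-2,3,5,6-tetramethoxyphenyl]-1-[methoxy(methyl)amino]prop-2-yn-1-olate (tetrahedral adduct, racemic) | [Li]OC(C#Cc1ccc(OCc2ccccc2)cc1)(N(C)OC)c1c(OC)c(OC)c(OCc2ccccc2)c(OC)c1OC | intermediate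
12 | 3-[4-(benzyloxy)phenyl]-1-[4-(benzyloxy)-2,3,5,6-tetramethoxyphenyl]prop-2-yn-1-one | O=C(C#Cc1ccc(OCc2ccccc2)cc1)c1c(OC)c(OC)c(OCc2ccccc2)c(OC)c1OC | intermediate
13 | 7-(benzyloxy)-2-[4-(benzyloxy)phenyl]-3-iodo-5,6,8-trimethoxy-1-methyl-4-oxo-4H-chromen-1-ium chloride | C[O+]1c2c(OC)c(OCc3ccccc3)c(OC)c(OC)c2C(=O)C(I)=C1c1ccc(OCc2ccccc2)cc1.[Cl-] | intermediate
14 | 7-(benzyloxy)-2-[4-(benzyloxy)phenyl]-3-iodo-5,6,8-trimethoxy-4H-chromen-4-one | O=c1c(I)c(-c2ccc(OCc3ccccc3)cc2)oc2c(OC)c(OCc3ccccc3)c(OC)c(OC)c12 | intermediate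
15 | 7-(benzyloxy)-2-[4-(benzyloxy)phenyl]-3,5,6,8-tetramethoxy-4H-chromen-4-one | COc1c(-c2ccc(OCc3ccccc3)cc2)oc2c(OC)c(OCc3ccccc3)c(OC)c(OC)c2c1=O | intermediate
16 | 7-hydroxy-2-(4-hydroxyphenyl)-3,5,6,8-tetramethoxy-4H-chromen-4-one (CNP0539397.0, achiral) | COc1c(O)c(OC)c2oc(-c3ccc(O)cc3)c(OC)c(=O)c2c1OC | target

## Summary

Total step count: 7.
Longest linear sequence: 6 steps (1 → 4 → 5 → 12 → 14 → 15 → 16; steps 1, 2, 4, 5, 6, 7).

## Three steps most likely to fail, with fallbacks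

**Step 6 (Cu-catalysed methoxylation of the hindered 3-iodide; risks are protodeiodination and methoxide attack at C2).** The fallback sets out from 14 and comes back at 15, and replaces the C–O coupling by a metalation–oxidation–alkylation sequence. Iodine–magnesium exchange on 14 with iPrMgCl·LiCl in THF at −40 °C gives the C3 Grignard reagent [7-(benzyloxy)-2-[4-(benzyloxy)phenyl]-5,6,8-trimethoxy-4-oxo-4H-chromen-3-yl]magnesium chloride F1. Trapping with B(OMe)3 gives the dimethyl chromen-3-ylboronate F2. Oxidation in the same pot with NaBO3·4H2O in aqueous THF gives the flavonol 7-(benzyloxy)-2-[4-(benzyloxy)phenyl]-3-hydroxy-5,6,8-trimethoxy-4H-chromen-4-one F3. O-Methylation of F3 with MeI/K2CO3 in acetone returns 15.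

**Step 5 (demethylative iodocyclisation; risks are iodination of the benzyloxyphenyl ring, 5-exo closure, or a sluggish reaction of the twisted 2,6-disubstituted aryl ketone).** The fallback sets out from 5 (through its aryllithium 10) and comes back at 15. It builds the 3-methoxychromone first and attaches the B ring last, so steps 4–6 are bypassed.
- Aryllithium 10 is acylated with N,2-dimethoxy-N-methylacetamide to give 1-[4-(benzyloxy)-2,3,5,6-tetramethoxyphenyl]-2-methoxyethan-1-one F4.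
- Chelation-controlled mono-demethylation of one of the two equivalent ortho-OMe groups with MgI2·OEt2 in toluene gives 1-[4-(benzyloxy)-2-hydroxy-3,5,6-trimethoxyphenyl]-2-methoxyethan-1-one F5.
- Condensation with DMF dimethyl acetal in toluene at 100 °C gives the enaminone (Z)-1-[4-(benzyloxy)-2-hydroxy-3,5,6-trimethoxyphenyl]-3-(dimethylamino)-2-methoxyprop-2-en-1-one F6.
- F6 cyclises with loss of dimethylamine in warm AcOH to 7-(benzyloxy)-3,5,6,8-tetramethoxy-4H-chromen-4-one F7.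
- TMPZnCl·LiCl in THF at rt zincates the only remaining ring C–H (C2) to give [7-(benzyloxy)-3,5,6,8-tetramethoxy-4-oxo-4H-chromen-2-yl]zinc chloride F8.
- Negishi coupling of F8 with 1-(benzyloxy)-4-iodobenzene (Pd(OAc)2/SPhos, THF, 50 °C) gives 15.

**Step 4 (aryllithium addition to the alkynyl Weinreb amide; risks are conjugate addition to the ynamide, amine addition to the ynone on work-up, or competing benzylic lithiation).** The fallback sets out from 5 and comes back at 12, and changes the C–C bond construction to aldehyde addition followed by oxidation. Aryllithium 10 is quenched with DMF to give 4-(benzyloxy)-2,3,5,6-tetramethoxybenzaldehyde F9. Addition of lithium acetylide 8 (from 6 and n-BuLi) in THF at −78 °C gives the racemic propargylic alcohol 3-[4-(benzyloxy)phenyl]-1-[4-(benzyloxy)-2,3,5,6-tetramethoxyphenyl]prop-2-yn-1-ol F10. Oxidation with MnO2 in CH2Cl2 gives ynone 12.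

## Further compounds

F1 | step 6 | [7-(benzyloxy)-2-[4-(benzyloxy)phenyl]-5,6,8-trimethoxy-4-oxo-4H-chromen-3-yl]magnesium chloride | Cl[Mg]c1c(-c2ccc(OCc3ccccc3)cc2)oc2c(OC)c(OCc3ccccc3)c(OC)c(OC)c2c1=O
F2 | step 6 | dimethyl [7-(benzyloxy)-2-[4-(benzyloxy)phenyl]-5,6,8-trimethoxy-4-oxo-4H-chromen-3-yl]boronate | COB(OC)c1c(-c2ccc(OCc3ccccc3)cc2)oc2c(OC)c(OCc3ccccc3)c(OC)c(OC)c2c1=O
F3 | step 6 | 7-(benzyloxy)-2-[4-(benzyloxy)phenyl]-3-hydroxy-5,6,8-trimethoxy-4H-chromen-4-one | O=c1c(O)c(-c2ccc(OCc3ccccc3)cc2)oc2c(OC)c(OCc3ccccc3)c(OC)c(OC)c12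
F4 | step 5 | 1-[4-(benzyloxy)-2,3,5,6-tetramethoxyphenyl]-2-methoxyethan-1-one | COCC(=O)c1c(OC)c(OC)c(OCc2ccccc2)c(OC)c1OC
F5 | step 5 | 1-[4-(benzyloxy)-2-hydroxy-3,5,6-trimethoxyphenyl]-2-methoxyethan-1-one | COCC(=O)c1c(O)c(OC)c(OCc2ccccc2)c(OC)c1OC
F6 | step 5 | (Z)-1-[4-(benzyloxy)-2-hydroxy-3,5,6-trimethoxyphenyl]-3-(dimethylamino)-2-methoxyprop-2-en-1-one | CO/C(=C\N(C)C)C(=O)c1c(O)c(OC)c(OCc2ccccc2)c(OC)c1OC
F7 | step 5 | 7-(benzyloxy)-3,5,6,8-tetramethoxy-4H-chromen-4-one | COc1coc2c(OC)c(OCc3ccccc3)c(OC)c(OC)c2c1=O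
F8 | step 5 | [7-(benzyloxy)-3,5,6,8-tetramethoxy-4-oxo-4H-chromen-2-yl]zinc chloride | COc1c([Zn]Cl)oc2c(OC)c(OCc3ccccc3)c(OC)c(OC)c2c1=O
F9 | step 4 | 4-(benzyloxy)-2,3,5,6-tetramethoxybenzaldehyde | COc1c(OC)c(C=O)c(OC)c(OC)c1OCc1ccccc1
F10 | step 4 | 3-[4-(benzyloxy)phenyl]-1-[4-(benzyloxy)-2,3,5,6-tetramethoxyphenyl]prop-2-yn-1-ol (racemic) | COc1c(OC)c(C(O)C#Cc2ccc(OCc3ccccc3)cc2)c(OC)c(OC)c1OCc1ccccc1
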